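(The earlier runs and the new flask were generated by integration for substances that don't exist, noise included.)

Two things are asked about this flask, the time of its largest amount of Q and that amount, and one number carries both.

in all of them: E 25.5 mM (fed, over 50 s)

| flask | G | remark | time |
|---|---|---|---|
| alpha | 8.5 mM | run made earlier |  |
| flask | 17 mM |  | 12 min |

alpha run (percent of the G charged)

| time / s | Q / % | Z / % |
|---|---|---|
| 10.0 | 5 | 0 |
| 25.0 | 10 | 12 |
| 50.0 | 12 | 40 |
| 80.0 | 9 | 60 |

(readings scatter by 1.5 percentage points)

- when, up to 12 min, the flask holds most Q
- the amount of Q, in percent of the G charged, at that time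

- the analysis behind the earlier runs scatters by 1.5 percentage points, standard deviation
- a reading or a percentage of Z counts all its forms, free or not

In the alpha run, between 25.0 s and 50.0 s, Q averaged 11.0 % while Z gained 28 percentage points. Amount held over amount passed per second gives a lifetime of Q of 9.82 s, a reading with its scatter.

Which given numbers must we know well? The longest time matters little, because this lifetime is far shorter than 12 min. The G charge, twice that of the alpha run, matters little at first, because E enters at the same rate and percentages of G are asked for. The dosing time matters, because with a lifetime shorter than the feed, Q follows its supply (a quasi-steady state), so the peak goes with the end of the feed. An error in the lifetime goes in proportion into the height, since Q held is supply times lifetime. We therefore reckon on a peak in this flask at 50 s, near the alpha reading of 12 %.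

The forecast, a little earlier and lower than ours, gives 0.75 min and 11 %, saying “Q should peak near the end of dosing”.

The flask gives 0.777 min and 11.3 %.

    G ⇌ L (K = 1.10, k = 0.0150 s⁻¹)
    G + E ⇌ Q (K = 160 M⁻¹, k = 2.50 M⁻¹ s⁻¹)
    J ⇌ Z, rate k3*(cs3 - [Z]) while solid is left; crystals form when [Z] > cs3 (solubility = 0.840 mM, k = 0.360 s⁻¹)
    Q ⇌ Z + X (K = 0.0150 M, k = 0.110 s⁻¹)

At that time 27.3 % of the G is still free in the flask. Divided by our lifetime, itself a reading, the peak gives a rough forward passage from Q to Z + X of 0.0115 s⁻¹ as a share of the G charged, the way back not counted. The neighbour flask, charged with 10 mM of E, peaks at 5.95 %, so with the same lifetime its rough forward passage at that peak is 0.00606 s⁻¹, about half that of the flask.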